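**Plan**
1. Retrosynthetic cuts, in order: the six O–Si bonds; the C8–dienyl bond (Stille); flavanone ring C at O1–C2 (oxa-Michael) and C2–C3 (Knoevenagel); the dihydrobenzofuran at O1–C2 and C2–C3 in one [4+1] event; the C3–aryl bond (Grignard).
2. Enabling feature: the dihydrobenzofuran oxygen O1 sits on ring B at C7a, ortho to C3a, which carries the doubly benzylic C3, so O1–C7a=C3a–C3 is a latent ortho-quinone methide. C2 is benzylic to the 4-hydroxyphenyl ring, so it can arrive as an aryl-stabilised sulfonium ylide carbon that still holds a leaving group for the O1–C2 closure.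
3. Forward order: ring B salicylaldehyde + 3,5-dioxygenated aryl Grignard → benzhydrol → sulfone; [4+1] annulation closes the dihydrofuran; Br → CHO; Knoevenagel with the ring A β-ketoester; asymmetric oxa-Michael/decarboxylation closes ring C; Stille coupling brings the (Z)-diene; fluoride removes all silyl groups.
4. Stereochemistry: dihydrobenzofuran C2/C3 (2R,3R) from the C2-symmetric (2R,5R)-2,5-dimethylthiolane ylide (face of the ylide carbon) and the trans-selective addition/SN2 closure; flavanone C2 (S) from a cinchona thiourea catalyst; the Z alkene from a trans-hydrostannation, kept in the Stille coupling.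
5. Helpers put in and taken out: tosyl group (quinone methide trigger), thiolane (chiral leaving group, recovered), tert-butyl ester (Michael activator, lost as isobutene and CO2), silyl ethers (fluoride-labile, so neither strong acid nor base meets the diene or the flavanone at the end).

Key step: step 9

Abbreviations: TBS = tert-butyldimethylsilyl, TIPS = triisopropylsilyl, Ts = 4-methylphenylsulfonyl.
Assumption: the absolute sense of induction of the (2R,5R)-thiolane ylide and of the quinidine-derived thiourea is taken by analogy with their behaviour in benzylide epoxidation and in flavanone formation; should either prove opposite, the enantiomeric sulfide (from the (2R,5R)-diol) or the quinine-derived pseudoenantiomer is used with no other change.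

**Route**

Step 1
Reactants: 1 (2S,5S)-hexane-2,5-diol
Product: 2 (2S,5S)-hexane-2,5-diyl dimethanesulfonate
Conditions: MsCl, Et3N, CH2Cl2, 0 °C
Reagents that add atoms: methanesulfonyl chloride CS(=O)(=O)Cl
Why: Mesylation of both secondary alcohols takes place at oxygen, so both stereocentres are kept.

Step 2
Reactants: 2 (2S,5S)-hexane-2,5-diyl dimethanesulfonate
Product: 3 (2R,5R)-2,5-dimethylthiolane
Conditions: Na2S·9H2O, DMSO, rt; distillation
Reagents that add atoms: sodium sulfide [Na+].[Na+].[S-2]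
Why: Double SN2 displacement by sulfide (the second a 5-exo-tet closure) inverts both centres and should give the C2-symmetric (2R,5R)-sulfide.

Step 3
Reactants: 4 4-[(tert-butyldimethylsilyl)oxy]benzaldehyde
Product: 5 {4-[(tert-butyldimethylsilyl)oxy]phenyl}methanol
Conditions: NaBH4, THF/EtOH, 0 °C
Reagents that add atoms: none
Why: Borohydride reduction of the aldehyde is fast at 0 °C and should leave the aryl silyl ether untouched.

Step 4
Reactants: 5 {4-[(tert-butyldimethylsilyl)oxy]phenyl}methanol; 3 (2R,5R)-2,5-dimethylthiolane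
Product: 7 (2R,5R)-1-{4-[(tert-butyldimethylsilyl)oxy]benzyl}-2,5-dimethylthiolan-1-ium trifluoromethanesulfonate, via 4-(TBS-oxy)benzyl bromide 6 (not isolated)
Conditions: CBr4, PPh3, CH2Cl2, 0 °C; silica plug; then 3, LiOSO2CF3, CH2Cl2/H2O, rt
Reagents that add atoms: lithium trifluoromethanesulfonate [Li+].[O-]S(=O)(=O)C(F)(F)F; carbon tetrabromide BrC(Br)(Br)Br (bromine held only in intermediate 6)
Why: Appel bromination followed by S-alkylation of the sulfide and anion exchange should give a single salt, because the C2 axis of the thiolane makes its two sulfur lone pairs equivalent.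

Step 5
Reactants: 8 5-bromo-2,4-dihydroxybenzaldehyde
Product: 9 5-bromo-2-hydroxy-4-[(triisopropylsilyl)oxy]benzaldehyde
Conditions: TIPSCl (1.05 equiv), imidazole, DMF, 0 °C
Reagents that add atoms: chlorotriisopropylsilane CC(C)[Si](Cl)(C(C)C)C(C)C
Why: Selective silylation of the more acidic 4-hydroxyl, since the 2-hydroxyl is hydrogen-bonded to the aldehyde and stays free.

Step 6
Reactants: 10 5-bromobenzene-1,3-diol
Product: 11 1-bromo-3,5-bis[(tert-butyldimethylsilyl)oxy]benzene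
Conditions: TBSCl (2.2 equiv), imidazole, DMF, rt
Reagents that add atoms: tert-butylchlorodimethylsilane CC(C)(C)[Si](C)(C)Cl
Why: Standard silylation of both phenols.

Step 7
Reactants: 11 1-bromo-3,5-bis[(tert-butyldimethylsilyl)oxy]benzene; 9 5-bromo-2-hydroxy-4-[(triisopropylsilyl)oxy]benzaldehyde
Product: 13 4-bromo-2-{[3,5-bis(TBS-oxy)phenyl](hydroxy)methyl}-5-(TIPS-oxy)phenol (racemic), via arylmagnesium bromide 12 (not isolated)
Conditions: 11, Mg, THF, 40 °C; 9, NaH (1.05 equiv), THF, 0 °C; then 12 (1.3 equiv), 0 °C to rt; aq. NH4Cl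
Reagents that add atoms: magnesium [Mg] (held only in intermediate 12)
Why: Grignard addition to the sodium salt of the salicylaldehyde should give the ortho-hydroxybenzhydrol; the aryl bromide of 9 does not exchange with an aryl Grignard, and the new carbinol centre is racemic and is erased in step 9.

Step 8
Reactants: 13 4-bromo-2-{[3,5-bis(TBS-oxy)phenyl](hydroxy)methyl}-5-(TIPS-oxy)phenol
Product: 14 4-bromo-2-{[3,5-bis(TBS-oxy)phenyl](tosyl)methyl}-5-(TIPS-oxy)phenol (racemic)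
Conditions: 4-methylbenzenesulfinic acid (freshly liberated from its sodium salt), CH2Cl2, rt
Reagents that add atoms: 4-methylbenzenesulfinic acid Cc1ccc(cc1)S(=O)O
Why: SN1-type substitution through the ortho-hydroxy/para-silyloxy-stabilised benzhydryl cation, with sulfinate attacking through sulfur, should give the bench-stable sulfone that releases the quinone methide under base.

Step 9
Reactants: 14 4-bromo-2-{[3,5-bis(TBS-oxy)phenyl](tosyl)methyl}-5-(TIPS-oxy)phenol; 7 (2R,5R)-1-{4-[(tert-butyldimethylsilyl)oxy]benzyl}-2,5-dimethylthiolan-1-ium trifluoromethanesulfonate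
Product: 18 (2R,3R)-5-bromo-3-[3,5-bis(TBS-oxy)phenyl]-2-[4-(TBS-oxy)phenyl]-6-(TIPS-oxy)-2,3-dihydro-1-benzofuran, via ortho-quinone methide 15 (not isolated), via sulfonium ylide 16 (not isolated), via phenoxide-sulfonium betaine 17 (not isolated)
Conditions: 7 (1.3 equiv), Cs2CO3 (3 equiv), CH2Cl2, 0 °C to rt
Reagents that add atoms: none
Why: Proposed new method: Cs2CO3 turns sulfone 14 into ortho-quinone methide 15 by E1cB loss of sulfinate and deprotonates salt 7 to the aryl-stabilised ylide 16, whose carbon adds to the exocyclic methide carbon (ring B re-aromatises, so the C2–C3 bond forms irreversibly) to give betaine 17, in which the phenoxide displaces the thiolane at the benzylic carbon and so forms the O1–C2 bond. The closest known reaction types are the base-mediated [4+1] annulation of such in situ ortho-quinone methides with carbonyl-stabilised sulfonium ylides to trans-2,3-dihydrobenzofurans and the Corey–Chaykovsky epoxidation with chiral benzyl sulfonium ylides; what is new is their union, an aryl-stabilised chiral ylide on a quinone methide. The one ring closed is the dihydrofuran, by a 5-exo-tet SN2 displacement with inversion at C2. C2 is controlled by the C2-symmetric (2R,5R)-thiolane, which gives a single ylide with one face screened by the flanking methyl group (inversion on closure then gives 2R), and C3 is controlled by the open, antiperiplanar transition state of the addition, which keeps the two aryl groups apart and leads to the trans (3R) product. The step needs C- over O-benzylation of the phenoxide, trans over cis, and one ylide face: the first is secured because the soft ylide carbon adds to the strongly electrophilic methide carbon faster than the phenoxide attacks the salt, the second by the irreversible addition and backside closure, the third by the sulfide, while the aryl bromide and the silyl ethers are inert to Cs2CO3.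

Step 10
Reactants: 18 (2R,3R)-5-bromo-3-[3,5-bis(TBS-oxy)phenyl]-2-[4-(TBS-oxy)phenyl]-6-(TIPS-oxy)-2,3-dihydro-1-benzofuran
Product: 20 (2R,3R)-3-[3,5-bis(TBS-oxy)phenyl]-2-[4-(TBS-oxy)phenyl]-6-(TIPS-oxy)-2,3-dihydro-1-benzofuran-5-carbaldehyde, via aryllithium 19 (not isolated)
Conditions: n-BuLi (1.1 equiv), THF, −78 °C, 10 min; DMF, −78 to 0 °C; aq. NH4Cl
Reagents that add atoms: N,N-dimethylformamide CN(C)C=O; n-butyllithium [Li]CCCC (lithium held only in intermediate 19)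
Why: Bromine–lithium exchange and Bouveault formylation; at −78 °C exchange outruns benzylic deprotonation, and the bulky TIPS group next to lithium resists the 1,3 O-to-C silyl shift, so both ring stereocentres should be untouched.

Step 11
Reactants: 21 1-(2,4,6-trihydroxyphenyl)ethan-1-one
Product: 22 1-{2,4-bis[(tert-butyldimethylsilyl)oxy]-6-hydroxyphenyl}ethan-1-one
Conditions: TBSCl (2.1 equiv), imidazole, CH2Cl2/DMF, 0 °C to rt
Reagents that add atoms: tert-butylchlorodimethylsilane CC(C)(C)[Si](C)(C)Cl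
Why: Silylation stops after two groups because the last hydroxyl is chelated to the ketone.

Step 12
Reactants: 22 1-{2,4-bis[(tert-butyldimethylsilyl)oxy]-6-hydroxyphenyl}ethan-1-one
Product: 23 1-{4,6-bis[(tert-butyldimethylsilyl)oxy]-2-hydroxy-3-iodophenyl}ethan-1-one
Conditions: N-iodosuccinimide (1.05 equiv), CH2Cl2, 0 °C, dark
Reagents that add atoms: N-iodosuccinimide O=C1CCC(=O)N1I
Why: Electrophilic aromatic iodination should go ortho to the free hydroxyl (C3), since the other open position lies between two bulky silyl ethers.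

Step 13
Reactants: 23 1-{4,6-bis[(tert-butyldimethylsilyl)oxy]-2-hydroxy-3-iodophenyl}ethan-1-one
Product: 24 tert-butyl 3-{4,6-bis[(tert-butyldimethylsilyl)oxy]-2-hydroxy-3-iodophenyl}-3-oxopropanoate
Conditions: LiN(SiMe3)2 (3.2 equiv), THF, −78 °C; Boc2O (1.1 equiv), −78 to −20 °C; aq. NH4Cl
Reagents that add atoms: di-tert-butyl dicarbonate CC(C)(C)OC(=O)OC(=O)OC(C)(C)C
Why: Claisen-type C-acylation of the phenoxide/enolate dianion; any O-Boc phenol formed first is carried to the same β-ketoester by Baker–Venkataraman-type acyl transfer.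

Step 14
Reactants: 24 tert-butyl 3-{4,6-bis[(tert-butyldimethylsilyl)oxy]-2-hydroxy-3-iodophenyl}-3-oxopropanoate; 20 (2R,3R)-3-[3,5-bis(TBS-oxy)phenyl]-2-[4-(TBS-oxy)phenyl]-6-(TIPS-oxy)-2,3-dihydro-1-benzofuran-5-carbaldehyde
Product: 25 tert-butyl 2-{4,6-bis(TBS-oxy)-2-hydroxy-3-iodobenzoyl}-3-{(2R,3R)-dihydrobenzofuran-5-yl}prop-2-enoate (alkene geometry not defined; both isomers converge)
Conditions: piperidine (0.2 equiv), AcOH (0.2 equiv), toluene, 4 Å molecular sieves, rt to 40 °C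
Reagents that add atoms: none
Why: Knoevenagel condensation of the active methylene with the aryl aldehyde under buffered amine catalysis, where the ketone-chelated phenol should not yet cyclise.

Step 15
Reactants: 25 tert-butyl 2-{4,6-bis(TBS-oxy)-2-hydroxy-3-iodobenzoyl}-3-{(2R,3R)-dihydrobenzofuran-5-yl}prop-2-enoate
Product: 28 (2S)-5,7-bis(TBS-oxy)-8-iodo-2-{(2R,3R)-3-[3,5-bis(TBS-oxy)phenyl]-2-[4-(TBS-oxy)phenyl]-6-(TIPS-oxy)-2,3-dihydro-1-benzofuran-5-yl}chroman-4-one, via flavanone tert-butyl ester 26 (not isolated), via flavanone β-keto acid 27 (not isolated)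
Conditions: 9-amino-9-deoxy-epi-quinidine 3,5-bis(trifluoromethyl)phenyl thiourea (10 mol%), toluene, −25 °C; then anhydrous TsOH, toluene, 80 °C
Reagents that add atoms: none
Why: Bifunctional thiourea-catalysed intramolecular oxa-Michael addition (the thiourea binds the β-ketoester and the quinuclidine guides the ring A phenol to one face of the β-carbon, so flavanone C2 should be set as S under catalyst control), then acid-mediated loss of isobutene and decarboxylation, which removes the activating ester and the labile C3 centre.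

Step 16
Reactants: 29 2-methylbut-1-en-3-yne
Product: 30 tributyl[(1Z)-3-methylbuta-1,3-dien-1-yl]stannane
Conditions: Bu3SnH, ZrCl4 (0.2 equiv), toluene, 0 °C
Reagents that add atoms: tributyltin hydride CCCC[SnH](CCCC)CCCC
Why: Lewis acid-catalysed trans-hydrostannation of the terminal alkyne places tin at the terminal carbon by anti addition and should give the Z dienylstannane.

Step 17
Reactants: 28 (2S)-5,7-bis(TBS-oxy)-8-iodo-2-{(2R,3R)-dihydrobenzofuran-5-yl}chroman-4-one; 30 tributyl[(1Z)-3-methylbuta-1,3-dien-1-yl]stannane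
Product: 31 (2S)-5,7-bis(TBS-oxy)-8-[(1Z)-3-methylbuta-1,3-dien-1-yl]-2-{(2R,3R)-3-[3,5-bis(TBS-oxy)phenyl]-2-[4-(TBS-oxy)phenyl]-6-(TIPS-oxy)-2,3-dihydro-1-benzofuran-5-yl}chroman-4-one
Conditions: Pd2(dba)3 (5 mol%), AsPh3 (20 mol%), CuI (10 mol%), DMF, 40 °C, dark
Reagents that add atoms: none
Why: Stille coupling runs without base, so the flavanone centre should not epimerise, and alkenyl transfer from tin occurs with retention of the Z geometry.

Step 18
Reactants: 31 (2S)-5,7-bis(TBS-oxy)-8-[(1Z)-3-methylbuta-1,3-dien-1-yl]-2-{(2R,3R)-dihydrobenzofuran-5-yl}chroman-4-one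
Product: 32 CNP0284772.1, (2S)-5,7-dihydroxy-2-[(2R,3R)-3-(3,5-dihydroxyphenyl)-6-hydroxy-2-(4-hydroxyphenyl)-2,3-dihydro-1-benzofuran-5-yl]-8-[(1Z)-3-methylbuta-1,3-dien-1-yl]chroman-4-one
Conditions: Bu4NF (7 equiv), AcOH (7 equiv), THF, 0 °C to rt, argon, dark; reversed-phase HPLC
Reagents that add atoms: none
Why: Fluoride-mediated cleavage of all six aryl silyl ethers; the acetic acid buffer keeps phenoxide low, so retro-oxa-Michael epimerisation of the flavanone and acid-triggered cyclisation of the diene onto the 7-hydroxyl should both be avoided.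

**Compound list**
1 | (2S,5S)-hexane-2,5-diol | C[C@H](O)CC[C@H](C)O | starting material
2 | (2S,5S)-hexane-2,5-diyl dimethanesulfonate | C[C@H](OS(C)(=O)=O)CC[C@H](C)OS(C)(=O)=O | intermediate
3 | (2R,5R)-2,5-dimethylthiolane | C[C@@H]1CC[C@@H](C)S1 | intermediate
4 | 4-[(tert-butyldimethylsilyl)oxy]benzaldehyde | O=Cc1ccc(O[Si](C)(C)C(C)(C)C)cc1 | starting material
5 | {4-[(tert-butyldimethylsilyl)oxy]phenyl}methanol | OCc1ccc(O[Si](C)(C)C(C)(C)C)cc1 | intermediate
6 | [4-(bromomethyl)phenoxy](tert-butyl)dimethylsilane | BrCc1ccc(O[Si](C)(C)C(C)(C)C)cc1 | intermediate (not isolated)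
7 | (2R,5R)-1-{4-[(tert-butyldimethylsilyl)oxy]benzyl}-2,5-dimethylthiolan-1-ium trifluoromethanesulfonate | C[C@@H]1CC[C@@H](C)[S+]1Cc1ccc(O[Si](C)(C)C(C)(C)C)cc1.[O-]S(=O)(=O)C(F)(F)F | intermediate
8 | 5-bromo-2,4-dihydroxybenzaldehyde | O=Cc1cc(Br)c(O)cc1O | starting material
9 | 5-bromo-2-hydroxy-4-[(triisopropylsilyl)oxy]benzaldehyde | O=Cc1cc(Br)c(O[Si](C(C)C)(C(C)C)C(C)C)cc1O | intermediate
10 | 5-bromobenzene-1,3-diol | Oc1cc(O)cc(Br)c1 | starting material
11 | 1-bromo-3,5-bis[(tert-butyldimethylsilyl)oxy]benzene | Brc1cc(O[Si](C)(C)C(C)(C)C)cc(O[Si](C)(C)C(C)(C)C)c1 | intermediate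
12 | {3,5-bis[(tert-butyldimethylsilyl)oxy]phenyl}magnesium bromide | Br[Mg]c1cc(O[Si](C)(C)C(C)(C)C)cc(O[Si](C)(C)C(C)(C)C)c1 | intermediate (not isolated)
13 | 4-bromo-2-{[3,5-bis(TBS-oxy)phenyl](hydroxy)methyl}-5-(TIPS-oxy)phenol, racemic | OC(c1cc(O[Si](C)(C)C(C)(C)C)cc(O[Si](C)(C)C(C)(C)C)c1)c1cc(Br)c(O[Si](C(C)C)(C(C)C)C(C)C)cc1O | intermediate
14 | 4-bromo-2-{[3,5-bis(TBS-oxy)phenyl](tosyl)methyl}-5-(TIPS-oxy)phenol, racemic | Cc1ccc(cc1)S(=O)(=O)C(c1cc(O[Si](C)(C)C(C)(C)C)cc(O[Si](C)(C)C(C)(C)C)c1)c1cc(Br)c(O[Si](C(C)C)(C(C)C)C(C)C)cc1O | intermediate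
15 | (6E)-4-bromo-6-{[3,5-bis(TBS-oxy)phenyl]methylidene}-3-(TIPS-oxy)cyclohexa-2,4-dien-1-one (ortho-quinone methide) | O=C1C=C(O[Si](C(C)C)(C(C)C)C(C)C)C(Br)=C/C1=C\c1cc(O[Si](C)(C)C(C)(C)C)cc(O[Si](C)(C)C(C)(C)C)c1 | intermediate (not isolated)
16 | (2R,5R)-2,5-dimethylthiolan-1-ium-1-yl[4-(TBS-oxy)phenyl]methanide (sulfonium ylide) | C[C@@H]1CC[C@@H](C)[S+]1[CH-]c1ccc(O[Si](C)(C)C(C)(C)C)cc1 | intermediate (not isolated)
17 | betaine: 4-bromo-2-{(1R,2S)-1-[3,5-bis(TBS-oxy)phenyl]-2-[(2R,5R)-2,5-dimethylthiolan-1-ium-1-yl]-2-[4-(TBS-oxy)phenyl]ethyl}-5-(TIPS-oxy)phenolate | [O-]c1cc(O[Si](C(C)C)(C(C)C)C(C)C)c(Br)cc1[C@@H](c1cc(O[Si](C)(C)C(C)(C)C)cc(O[Si](C)(C)C(C)(C)C)c1)[C@@H](c1ccc(O[Si](C)(C)C(C)(C)C)cc1)[S+]1[C@H](C)CC[C@H]1C | intermediate (not isolated)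
18 | (2R,3R)-5-bromo-3-[3,5-bis(TBS-oxy)phenyl]-2-[4-(TBS-oxy)phenyl]-6-(TIPS-oxy)-2,3-dihydro-1-benzofuran | Brc1cc2c(cc1O[Si](C(C)C)(C(C)C)C(C)C)O[C@@H](c1ccc(O[Si](C)(C)C(C)(C)C)cc1)[C@@H]2c1cc(O[Si](C)(C)C(C)(C)C)cc(O[Si](C)(C)C(C)(C)C)c1 | intermediate
19 | (2R,3R)-5-lithio-3-[3,5-bis(TBS-oxy)phenyl]-2-[4-(TBS-oxy)phenyl]-6-(TIPS-oxy)-2,3-dihydro-1-benzofuran | [Li]c1cc2c(cc1O[Si](C(C)C)(C(C)C)C(C)C)O[C@@H](c1ccc(O[Si](C)(C)C(C)(C)C)cc1)[C@@H]2c1cc(O[Si](C)(C)C(C)(C)C)cc(O[Si](C)(C)C(C)(C)C)c1 | intermediate (not isolated)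
20 | (2R,3R)-3-[3,5-bis(TBS-oxy)phenyl]-2-[4-(TBS-oxy)phenyl]-6-(TIPS-oxy)-2,3-dihydro-1-benzofuran-5-carbaldehyde | O=Cc1cc2c(cc1O[Si](C(C)C)(C(C)C)C(C)C)O[C@@H](c1ccc(O[Si](C)(C)C(C)(C)C)cc1)[C@@H]2c1cc(O[Si](C)(C)C(C)(C)C)cc(O[Si](C)(C)C(C)(C)C)c1 | intermediate
21 | 1-(2,4,6-trihydroxyphenyl)ethan-1-one | CC(=O)c1c(O)cc(O)cc1O | starting material
22 | 1-{2,4-bis[(tert-butyldimethylsilyl)oxy]-6-hydroxyphenyl}ethan-1-one | CC(=O)c1c(O)cc(O[Si](C)(C)C(C)(C)C)cc1O[Si](C)(C)C(C)(C)C | intermediate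
23 | 1-{4,6-bis[(tert-butyldimethylsilyl)oxy]-2-hydroxy-3-iodophenyl}ethan-1-one | CC(=O)c1c(O)c(I)c(O[Si](C)(C)C(C)(C)C)cc1O[Si](C)(C)C(C)(C)C | intermediate
24 | tert-butyl 3-{4,6-bis[(tert-butyldimethylsilyl)oxy]-2-hydroxy-3-iodophenyl}-3-oxopropanoate | CC(C)(C)OC(=O)CC(=O)c1c(O)c(I)c(O[Si](C)(C)C(C)(C)C)cc1O[Si](C)(C)C(C)(C)C | intermediate
25 | tert-butyl 2-{4,6-bis(TBS-oxy)-2-hydroxy-3-iodobenzoyl}-3-{(2R,3R)-3-[3,5-bis(TBS-oxy)phenyl]-2-[4-(TBS-oxy)phenyl]-6-(TIPS-oxy)-2,3-dihydro-1-benzofuran-5-yl}prop-2-enoate (E/Z not defined) | CC(C)(C)OC(=O)C(=Cc1cc2c(cc1O[Si](C(C)C)(C(C)C)C(C)C)O[C@@H](c1ccc(O[Si](C)(C)C(C)(C)C)cc1)[C@@H]2c1cc(O[Si](C)(C)C(C)(C)C)cc(O[Si](C)(C)C(C)(C)C)c1)C(=O)c1c(O)c(I)c(O[Si](C)(C)C(C)(C)C)cc1O[Si](C)(C)C(C)(C)C | intermediate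
26 | tert-butyl (2S,3R)-5,7-bis(TBS-oxy)-8-iodo-4-oxo-2-{(2R,3R)-dihydrobenzofuran-5-yl}chromane-3-carboxylate (trans; in equilibrium with its enol) | Ic1c(O[Si](C)(C)C(C)(C)C)cc(O[Si](C)(C)C(C)(C)C)c2c1O[C@H](c1cc3c(cc1O[Si](C(C)C)(C(C)C)C(C)C)O[C@@H](c1ccc(O[Si](C)(C)C(C)(C)C)cc1)[C@@H]3c1cc(O[Si](C)(C)C(C)(C)C)cc(O[Si](C)(C)C(C)(C)C)c1)[C@@H](C(=O)OC(C)(C)C)C2=O | intermediate (not isolated)
27 | (2S,3R)-5,7-bis(TBS-oxy)-8-iodo-4-oxo-2-{(2R,3R)-dihydrobenzofuran-5-yl}chromane-3-carboxylic acid | Ic1c(O[Si](C)(C)C(C)(C)C)cc(O[Si](C)(C)C(C)(C)C)c2c1O[C@H](c1cc3c(cc1O[Si](C(C)C)(C(C)C)C(C)C)O[C@@H](c1ccc(O[Si](C)(C)C(C)(C)C)cc1)[C@@H]3c1cc(O[Si](C)(C)C(C)(C)C)cc(O[Si](C)(C)C(C)(C)C)c1)[C@@H](C(=O)O)C2=O | intermediate (not isolated)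
28 | (2S)-5,7-bis(TBS-oxy)-8-iodo-2-{(2R,3R)-3-[3,5-bis(TBS-oxy)phenyl]-2-[4-(TBS-oxy)phenyl]-6-(TIPS-oxy)-2,3-dihydro-1-benzofuran-5-yl}chroman-4-one | Ic1c(O[Si](C)(C)C(C)(C)C)cc(O[Si](C)(C)C(C)(C)C)c2c1O[C@H](c1cc3c(cc1O[Si](C(C)C)(C(C)C)C(C)C)O[C@@H](c1ccc(O[Si](C)(C)C(C)(C)C)cc1)[C@@H]3c1cc(O[Si](C)(C)C(C)(C)C)cc(O[Si](C)(C)C(C)(C)C)c1)CC2=O | intermediate
29 | 2-methylbut-1-en-3-yne | C=C(C)C#C | starting material
30 | tributyl[(1Z)-3-methylbuta-1,3-dien-1-yl]stannane | C=C(C)/C=C\[Sn](CCCC)(CCCC)CCCC | intermediate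
31 | (2S)-5,7-bis(TBS-oxy)-8-[(1Z)-3-methylbuta-1,3-dien-1-yl]-2-{(2R,3R)-3-[3,5-bis(TBS-oxy)phenyl]-2-[4-(TBS-oxy)phenyl]-6-(TIPS-oxy)-2,3-dihydro-1-benzofuran-5-yl}chroman-4-one | C=C(C)/C=C\c1c(O[Si](C)(C)C(C)(C)C)cc(O[Si](C)(C)C(C)(C)C)c2c1O[C@H](c1cc3c(cc1O[Si](C(C)C)(C(C)C)C(C)C)O[C@@H](c1ccc(O[Si](C)(C)C(C)(C)C)cc1)[C@@H]3c1cc(O[Si](C)(C)C(C)(C)C)cc(O[Si](C)(C)C(C)(C)C)c1)CC2=O | intermediate
32 | CNP0284772.1 | C=C(C)/C=C\c1c(O)cc(O)c2c1O[C@H](c1cc3c(cc1O)O[C@@H](c1ccc(O)cc1)[C@@H]3c1cc(O)cc(O)c1)CC2=O | target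

**Step count**
Total steps: 18. Longest linear sequence: 9 (steps 6, 7, 8, 9, 10, 14, 15, 17, 18).

**Three steps most likely to fail**

Step 9 (bears the label). What may go wrong: poor facial selectivity at the ylide carbon, erosion of the trans relationship, and competing O-benzylation of the phenoxide by the sulfonium salt or ylide rearrangement. Fallback with known chemistry, from 13 back to 18 by a different ring-closing bond: 13 is oxidised (MnO2, CH2Cl2) to the 2-hydroxybenzophenone F1. F1 is etherified with alcohol 5 under Mitsunobu conditions (PPh3, diisopropyl azodicarboxylate, THF) to the aryl benzyl ether F2. F2 is condensed with N2H4·H2O (EtOH, AcOH cat., 70 °C) to the hydrazone F3. F3 is oxidised with MnO2 to the diaryl diazomethane F4, which is treated without isolation with the dirhodium tetracarboxylate Rh2(PTAD)4 (the enantiomer that sets 3R). Donor/donor carbene insertion into the benzylic C–H bond of the ether should give the cis-(2S,3R)-dihydrobenzofuran F5. Brief treatment of F5 with a catalytic acid (CF3CO2H, CH2Cl2, 0 °C) should epimerise C2 through the ring-opened para-silyloxybenzyl cation to the trans compound 18.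

Step 15. What may go wrong: low facial selectivity in the oxa-Michael addition (bulky ortho-silyloxy ring B, electron-rich β-carbon, possible mismatch with the remote centres), epimerisation at flavanone C2 by retro-oxa-Michael during the hot acid decarboxylation, and partial loss of silyl ethers under TsOH. Fallback, from 23 and 20 back to 28, replacing catalyst control by separation with recycling: amine-catalysed Claisen–Schmidt condensation of 23 with 20 (pyrrolidine/AcOH, MeCN, 40 °C) should give the chalcone F6. Under the same conditions F6 equilibrates by oxa-Michael closure to 28 and its (2R)-epimer F7. The two are separated by preparative HPLC, and F7 is returned to the amine equilibration until converted.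

Step 17. What may go wrong: slow coupling at the doubly ortho-substituted C8, Z-to-E isomerisation of the dienyl group on palladium, and protodestannylation. Fallback, from 28 back to 31, building the alkene by reduction instead of transfer: Sonogashira coupling of 28 with enyne 29 (Pd(PPh3)2Cl2, CuI, i-Pr2NH, THF, 45 °C) should give the aryl enyne F8. Z-selective semireduction of the conjugated triple bond of F8 with zinc activated by Cu(OAc)2 and AgNO3 (MeOH/H2O, 40 °C) should then give 31.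

Further compounds
F1 | step 9 | [2-hydroxy-5-bromo-4-(TIPS-oxy)phenyl][3,5-bis(TBS-oxy)phenyl]methanone | O=C(c1cc(O[Si](C)(C)C(C)(C)C)cc(O[Si](C)(C)C(C)(C)C)c1)c1cc(Br)c(O[Si](C(C)C)(C(C)C)C(C)C)cc1O
F2 | step 9 | {5-bromo-2-[4-(TBS-oxy)benzyloxy]-4-(TIPS-oxy)phenyl}[3,5-bis(TBS-oxy)phenyl]methanone | O=C(c1cc(O[Si](C)(C)C(C)(C)C)cc(O[Si](C)(C)C(C)(C)C)c1)c1cc(Br)c(O[Si](C(C)C)(C(C)C)C(C)C)cc1OCc1ccc(O[Si](C)(C)C(C)(C)C)cc1
F3 | step 9 | hydrazone of F2 (E/Z not defined) | NN=C(c1cc(O[Si](C)(C)C(C)(C)C)cc(O[Si](C)(C)C(C)(C)C)c1)c1cc(Br)c(O[Si](C(C)C)(C(C)C)C(C)C)cc1OCc1ccc(O[Si](C)(C)C(C)(C)C)cc1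
F4 | step 9 | {5-bromo-2-[4-(TBS-oxy)benzyloxy]-4-(TIPS-oxy)phenyl}[3,5-bis(TBS-oxy)phenyl]diazomethane | [N-]=[N+]=C(c1cc(O[Si](C)(C)C(C)(C)C)cc(O[Si](C)(C)C(C)(C)C)c1)c1cc(Br)c(O[Si](C(C)C)(C(C)C)C(C)C)cc1OCc1ccc(O[Si](C)(C)C(C)(C)C)cc1
F5 | step 9 | (2S,3R)-5-bromo-3-[3,5-bis(TBS-oxy)phenyl]-2-[4-(TBS-oxy)phenyl]-6-(TIPS-oxy)-2,3-dihydro-1-benzofuran (cis) | Brc1cc2c(cc1O[Si](C(C)C)(C(C)C)C(C)C)O[C@H](c1ccc(O[Si](C)(C)C(C)(C)C)cc1)[C@@H]2c1cc(O[Si](C)(C)C(C)(C)C)cc(O[Si](C)(C)C(C)(C)C)c1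
F6 | step 15 | (2E)-1-{4,6-bis(TBS-oxy)-2-hydroxy-3-iodophenyl}-3-{(2R,3R)-3-[3,5-bis(TBS-oxy)phenyl]-2-[4-(TBS-oxy)phenyl]-6-(TIPS-oxy)-2,3-dihydro-1-benzofuran-5-yl}prop-2-en-1-one | O=C(/C=C/c1cc2c(cc1O[Si](C(C)C)(C(C)C)C(C)C)O[C@@H](c1ccc(O[Si](C)(C)C(C)(C)C)cc1)[C@@H]2c1cc(O[Si](C)(C)C(C)(C)C)cc(O[Si](C)(C)C(C)(C)C)c1)c1c(O)c(I)c(O[Si](C)(C)C(C)(C)C)cc1O[Si](C)(C)C(C)(C)C
F7 | step 15 | (2R)-epimer of 28 | Ic1c(O[Si](C)(C)C(C)(C)C)cc(O[Si](C)(C)C(C)(C)C)c2c1O[C@@H](c1cc3c(cc1O[Si](C(C)C)(C(C)C)C(C)C)O[C@@H](c1ccc(O[Si](C)(C)C(C)(C)C)cc1)[C@@H]3c1cc(O[Si](C)(C)C(C)(C)C)cc(O[Si](C)(C)C(C)(C)C)c1)CC2=O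
F8 | step 17 | (2S)-5,7-bis(TBS-oxy)-8-(3-methylbut-3-en-1-yn-1-yl)-2-{(2R,3R)-3-[3,5-bis(TBS-oxy)phenyl]-2-[4-(TBS-oxy)phenyl]-6-(TIPS-oxy)-2,3-dihydro-1-benzofuran-5-yl}chroman-4-one | C=C(C)C#Cc1c(O[Si](C)(C)C(C)(C)C)cc(O[Si](C)(C)C(C)(C)C)c2c1O[C@H](c1cc3c(cc1O[Si](C(C)C)(C(C)C)C(C)C)O[C@@H](c1ccc(O[Si](C)(C)C(C)(C)C)cc1)[C@@H]3c1cc(O[Si](C)(C)C(C)(C)C)cc(O[Si](C)(C)C(C)(C)C)c1)CC2=O
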